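**Retrosynthetic overview**
1. Ring A is made last, on the finished ring C enone. C8–C8a comes from a vinylogous Mukaiyama–Michael addition of a dioxinone dienol silane followed by Pd(II) dehydrosilylation, and C4a–C5 from a thermal acylketene closure that aromatises directly to the 5,7-diol.
2. The strategy rests on the O1–C2(H)(aryl)–C3H2–C4(=O) segment of ring C with its C4a=C8a vinylogous-ester double bond. It is cut at C2–C3 and O1–C8a into the B-ring aldehyde (formyl carbon = C2, the only stereocentre) and trans-1-methoxy-3-(trimethylsilyloxy)buta-1,3-diene, which are joined by a catalytic enantioselective hetero-Diels–Alder reaction.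
3. The aldehyde is cut at the aryl–prenyl bond (Suzuki–Miyaura at C–Br) and at the pyran ring (condensation/oxa-6π closure of 5-bromo-2,4-dihydroxybenzaldehyde with 3-methylbut-2-enal). Bromine blocks the second ortho position and marks the prenyl site.
4. Order of ring formation: benzene ring B (bought) → dimethylpyran ring → ring C (step 4, sets 2S) → ring A; MOM removal ends the route.

Key step: step 4

Abbreviation: ArB = 5-(methoxymethoxy)-2,2-dimethyl-8-(3-methylbut-2-enyl)-2H-chromen-6-yl.

Assumption: the (S)-configured biaryl ligand is taken to direct the diene to the Si face of the aldehyde (2S), the sense usually seen for (S)-biaryloxide–titanium additions to aryl aldehydes; if the first run shows the opposite sense, the (R)-ligand is used with no other change.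

**Route**

Step 1
Reactants: 1 5-bromo-2,4-dihydroxybenzaldehyde; 2 3-methylbut-2-enal
Product: 4 8-bromo-5-hydroxy-2,2-dimethyl-2H-chromene-6-carbaldehyde, via o-quinone methide 3 (not isolated)
Conditions: Ca(OH)2 (promoter), MeOH, rt
Reagents that add atoms: none
Why: Base-mediated chromenylation (aldol-type C-alkylation at C3 between the two oxygens, dehydration to the o-quinone methide, oxa-6π electrocyclisation); C5 is blocked by bromine and the 2-OH is held in the chelate with the formyl group, so only the C3/4-oxygen pair can close the pyran.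

Step 2
Reactants: 4 8-bromo-5-hydroxy-2,2-dimethyl-2H-chromene-6-carbaldehyde
Product: 5 8-bromo-5-(methoxymethoxy)-2,2-dimethyl-2H-chromene-6-carbaldehyde
Conditions: MOMCl, iPr2NEt, CH2Cl2, 0 °C → rt
Reagents that add atoms: chloromethyl methyl ether, COCCl
Why: O-alkylation of the chelated phenol with an α-chloro ether (MOM protection); the amine base leaves the aldehyde, the aryl bromide and the chromene untouched.

Step 3
Reactants: 5 8-bromo-5-(methoxymethoxy)-2,2-dimethyl-2H-chromene-6-carbaldehyde; 6 4,4,5,5-tetramethyl-2-(3-methylbut-2-enyl)-1,3,2-dioxaborolane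
Product: 7 5-(methoxymethoxy)-2,2-dimethyl-8-(3-methylbut-2-enyl)-2H-chromene-6-carbaldehyde
Conditions: Pd(dppf)Cl2·CH2Cl2 (5 mol%), K3PO4, THF–H2O (10:1), 70 °C
Reagents that add atoms: none
Why: Suzuki–Miyaura allyl–aryl coupling; reductive elimination at the unsubstituted allyl terminus should give the linear prenyl arene, and the aldehyde, MOM ether and chromene are inert to Pd(0)/phosphate.

Step 4
Reactants: 7 5-(methoxymethoxy)-2,2-dimethyl-8-(3-methylbut-2-enyl)-2H-chromene-6-carbaldehyde; 8 trans-1-methoxy-3-(trimethylsilyloxy)buta-1,3-diene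
Product: 10 (2S)-2-[5-(methoxymethoxy)-2,2-dimethyl-8-(3-methylbut-2-enyl)-2H-chromen-6-yl]-2,3-dihydro-4H-pyran-4-one, via silyl aldol adduct 9 (not isolated)
Conditions: (S)-H8-BINOL (22 mol%), Ti(OiPr)4 (20 mol%), 4 Å MS, toluene, 0 °C; then TFA (cat.), CH2Cl2, 0 °C, short
Reagents that add atoms: none
Why: The titanium biaryloxide binds the formyl oxygen of 7 and the unsubstituted CH2 terminus of the diene attacks the carbonyl carbon, which becomes C2; with this catalyst class the addition runs as a Mukaiyama aldol to 9, and brief acid lets the C2 oxygen add to the methoxy-bearing enone terminus and expel methanol, so the net result is the hetero-Diels–Alder adduct. The closest known reaction type is the BINOL/H8-BINOL–Ti(IV)-catalysed hetero-Diels–Alder (aldol–cyclisation) reaction of 1-alkoxy-3-siloxydienes with aryl aldehydes, ortho-alkoxybenzaldehydes included. Ring C closes as a six-membered dihydropyranone through the O1–C8a bond, by 6-endo oxa-conjugate addition–elimination in the stepwise manifold or by a concerted asynchronous [4+2] if the catalyst operates that way. C2 is the only new stereocentre and is set by catalyst control: the (S)-ligand should shield the Re face so that the diene adds to the Si face, which is 2S because O1 > aryl > C3. The step needs enantiofacial, regio- and chemoselectivity: the diene polarity fixes C–C bonding at its nucleophilic CH2 terminus, the aldehyde is the only group the Lewis acid activates (chromene and prenyl olefins are spectators), and the ortho-MOM oxygen offers a second binding point that rigidifies the aldehyde–titanium complex. The acid closure is kept cold and short because the carbinol carbon is a 2,4-dioxygenated benzylic position.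

Step 5
Reactants: 11 2,2,6-trimethyl-4H-1,3-dioxin-4-one
Product: 13 trimethyl[(2,2-dimethyl-6-methylidene-6H-1,3-dioxin-4-yl)oxy]silane, via lithium dienolate 12 (not isolated)
Conditions: LDA, THF, −78 °C; TMSCl, −78 °C → rt
Reagents that add atoms: chlorotrimethylsilane, C[Si](C)(C)Cl
Why: γ-Deprotonation of the vinylogous ester and O-silylation of the lithium dienolate is the standard preparation of this vinylogous Mukaiyama nucleophile.

Step 6
Reactants: 10 (2S)-2-ArB-2,3-dihydro-4H-pyran-4-one; 13 trimethyl[(2,2-dimethyl-6-methylidene-6H-1,3-dioxin-4-yl)oxy]silane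
Product: 15 6-{[(2S)-2-ArB-4-oxo-3,4-dihydro-2H-pyran-6-yl]methyl}-2,2-dimethyl-4H-1,3-dioxin-4-one, via enol silane 14 (not isolated)
Conditions: TMSOTf (10 mol%), CH2Cl2, −78 °C; Et3N, concentrate; Pd(OAc)2 (1.1 equiv), MeCN, rt
Reagents that add atoms: none
Why: Vinylogous Mukaiyama–Michael addition to the silyl-triflate-activated dihydropyranone at C6 (future C8a) with silyl transfer gives the regiodefined enol silane 14 (axial attack, 2,6-trans, of no consequence), and in the Saegusa–Ito oxidation β-hydride elimination is possible only toward C6–H, which restores the vinylogous ester with the C8 carbon attached while C2 never becomes part of an enolate.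

Step 7
Reactants: 15 6-{[(2S)-2-ArB-4-oxo-3,4-dihydro-2H-pyran-6-yl]methyl}-2,2-dimethyl-4H-1,3-dioxin-4-one
Product: 17 (2S)-5,7-dihydroxy-2-[5-(methoxymethoxy)-2,2-dimethyl-8-(3-methylbut-2-enyl)-2H-chromen-6-yl]-2,3-dihydro-4H-chromen-4-one, via acylketene 16 (not isolated)
Conditions: dry toluene (5 mM), 110 °C
Reagents that add atoms: none
Why: Proposed new method: heating the dioxinone should release acetone by retro-[4+2] and give acylketene 16; enolisation of its C7 ketone toward the doubly activated C8 methylene gives a dienylketene whose 6π electrocyclisation joins the ketene carbon (C5) to C4a (equivalently, the ketene carbon acylates the nucleophilic α-carbon of the vinylogous ester), a six-membered closure that O-attack cannot rival because it would need a four- or eight-membered ring; tautomerisation of the dienone then gives the aromatic 5,7-diol at the correct oxidation level with no base present, so C2 is not at risk. The closest known reaction types are the dienylketene electrocyclisation to phenols (Danheiser benzannulation) and the dioxinone-to-acylketene thermolysis used in resorcylate aromatisations.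

Step 8
Reactants: 17 (2S)-5,7-dihydroxy-2-[5-(methoxymethoxy)-2,2-dimethyl-8-(3-methylbut-2-enyl)-2H-chromen-6-yl]-2,3-dihydro-4H-chromen-4-one
Product: 18 (2S)-5,7-dihydroxy-2-[5-hydroxy-2,2-dimethyl-8-(3-methylbut-2-enyl)-2H-chromen-6-yl]-2,3-dihydro-4H-chromen-4-one
Conditions: HCl (1.25 M in MeOH), rt → 40 °C
Reagents that add atoms: none
Why: Acid-catalysed acetal exchange with methanol removes the MOM group; the freed 2'-OH is para to the prenyl group and cannot cyclise onto it, and dilute acid at or below 40 °C should not open the flavanone at C2.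

**Compound list**
1 | 5-bromo-2,4-dihydroxybenzaldehyde | O=Cc1cc(Br)c(O)cc1O | starting material
2 | 3-methylbut-2-enal | CC(C)=CC=O | starting material
3 | 5-bromo-2-hydroxy-3-(3-methylbut-2-enylidene)-4-oxocyclohexa-1,5-diene-1-carbaldehyde (o-quinone methide) | O=CC1=C(O)C(=CC=C(C)C)C(=O)C(Br)=C1 | intermediate
4 | 8-bromo-5-hydroxy-2,2-dimethyl-2H-chromene-6-carbaldehyde | O=Cc1cc(Br)c2OC(C)(C)C=Cc2c1O | intermediate
5 | 8-bromo-5-(methoxymethoxy)-2,2-dimethyl-2H-chromene-6-carbaldehyde | COCOc1c(C=O)cc(Br)c2OC(C)(C)C=Cc12 | intermediate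
6 | 4,4,5,5-tetramethyl-2-(3-methylbut-2-enyl)-1,3,2-dioxaborolane | CC(C)=CCB1OC(C)(C)C(C)(C)O1 | starting material
7 | 5-(methoxymethoxy)-2,2-dimethyl-8-(3-methylbut-2-enyl)-2H-chromene-6-carbaldehyde | CC(C)=CCc1cc(C=O)c(OCOC)c2c1OC(C)(C)C=C2 | intermediate
8 | trans-1-methoxy-3-(trimethylsilyloxy)buta-1,3-diene | CO/C=C/C(=C)O[Si](C)(C)C | starting material
9 | (1E,5S)-1-methoxy-5-ArB-5-(trimethylsilyloxy)pent-1-en-3-one | CO/C=C/C(=O)C[C@H](O[Si](C)(C)C)c1cc(CC=C(C)C)c2OC(C)(C)C=Cc2c1OCOC | intermediate
10 | (2S)-2-[5-(methoxymethoxy)-2,2-dimethyl-8-(3-methylbut-2-enyl)-2H-chromen-6-yl]-2,3-dihydro-4H-pyran-4-one | CC(C)=CCc1cc([C@@H]2CC(=O)C=CO2)c(OCOC)c2c1OC(C)(C)C=C2 | intermediate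
11 | 2,2,6-trimethyl-4H-1,3-dioxin-4-one | CC1=CC(=O)OC(C)(C)O1 | starting material
12 | lithium 2,2-dimethyl-6-methylidene-6H-1,3-dioxin-4-olate | [Li]OC1=CC(=C)OC(C)(C)O1 | intermediate
13 | trimethyl[(2,2-dimethyl-6-methylidene-6H-1,3-dioxin-4-yl)oxy]silane | C=C1C=C(O[Si](C)(C)C)OC(C)(C)O1 | intermediate
14 | 6-{[(2R,6S)-6-ArB-4-(trimethylsilyloxy)-5,6-dihydro-2H-pyran-2-yl]methyl}-2,2-dimethyl-4H-1,3-dioxin-4-one (2,6-trans) | C[Si](C)(C)OC1=C[C@@H](CC2=CC(=O)OC(C)(C)O2)O[C@H](c2cc(CC=C(C)C)c3OC(C)(C)C=Cc3c2OCOC)C1 | intermediate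
15 | 6-{[(2S)-2-ArB-4-oxo-3,4-dihydro-2H-pyran-6-yl]methyl}-2,2-dimethyl-4H-1,3-dioxin-4-one | O=C1C=C(CC2=CC(=O)OC(C)(C)O2)O[C@H](c2cc(CC=C(C)C)c3OC(C)(C)C=Cc3c2OCOC)C1 | intermediate
16 | 4-[(2S)-2-ArB-4-oxo-3,4-dihydro-2H-pyran-6-yl]-3-oxobut-1-en-1-one (acylketene) | O=C=CC(=O)CC1=CC(=O)C[C@@H](c2cc(CC=C(C)C)c3OC(C)(C)C=Cc3c2OCOC)O1 | intermediate
17 | (2S)-5,7-dihydroxy-2-[5-(methoxymethoxy)-2,2-dimethyl-8-(3-methylbut-2-enyl)-2H-chromen-6-yl]-2,3-dihydro-4H-chromen-4-one | CC(C)=CCc1cc([C@@H]2CC(=O)c3c(O)cc(O)cc3O2)c(OCOC)c2c1OC(C)(C)C=C2 | intermediate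
18 | (2S)-5,7-dihydroxy-2-[5-hydroxy-2,2-dimethyl-8-(3-methylbut-2-enyl)-2H-chromen-6-yl]-2,3-dihydro-4H-chromen-4-one | CC(C)=CCc1cc([C@@H]2CC(=O)c3c(O)cc(O)cc3O2)c(O)c2c1OC(C)(C)C=C2 | target

**Step count**
Total steps: 8. Longest linear sequence: 7 (steps 1, 2, 3, 4, 6, 7, 8); step 5 is a one-step side branch.

**Steps most likely to fail**

1. Step 7 (proposed new method). The acylketene may be consumed by dimerisation, or by O-acylation of the phenols of product already formed, faster than it closes onto C4a; the closure may also stall before aromatisation. The fallback sets out from 15 and comes back at 17 using known chemistry. 15 is heated in toluene at 110 °C with methanol so that the acylketene is intercepted as the β-keto ester methyl 4-[(2S)-2-ArB-4-oxo-3,4-dihydro-2H-pyran-6-yl]-3-oxobutanoate F1. Ring A is then closed by an intramolecular Claisen (Dieckmann-type) condensation of the extended dienolate (deprotonation at C8, attack of C4a on the ester; NaOMe, MeOH, 0 °C → rt). This is the acylphloroglucinol-forming cyclisation known for polyketide-type 3,5-dioxo esters, and the product aromatises spontaneously to 17. The reaction is quenched with acid as soon as conversion is complete to limit base-induced opening of ring C at C2.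

2. Step 4 (key step). Facial discrimination may be insufficient, because the ortho-MOM ether can chelate titanium and change the geometry of the bound aldehyde. Addition to the electron-rich aldehyde may be slow. The configuration may erode, or dehydration may occur, through ionisation of the doubly oxygen-activated benzylic carbinol during the acid closure. The fallback sets out from 7 and comes back at 10, forming the same two bonds by a reagent-controlled aldol followed by cyclisation. (E)-4-Chlorobut-3-en-2-one is enolised with iPr2NEt and the antipode of Ipc2BCl that directs attack to the Si face, and is added to 7 at −78 °C. Non-oxidative work-up should give (1E,5S)-1-chloro-5-hydroxy-5-ArB-pent-1-en-3-one F2. Base-mediated 6-endo addition–elimination (iPr2NEt with a silyl triflate, or K2CO3 in MeOH) then closes ring C with loss of HCl to give 10, with no acid contact at the benzylic carbinol.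

3. Step 6. The silyl triflate may cleave the MOM ether or open ring C reversibly at the benzylic C2–O1 bond of the silyloxy-oxocarbenium ion, with loss of enantiopurity. Pd(II) may engage the prenyl or chromene olefins, or the enol silane may be protodesilylated to the saturated ketone instead of being oxidised. The fallback sets out from 10 and comes back at 15, carrying the oxidation level as a leaving group instead of using a palladium oxidation. 10 is α-iodinated (I2, pyridine, CH2Cl2) to (2S)-2-ArB-5-iodo-2,3-dihydro-4H-pyran-4-one F3. Mukaiyama–Michael addition of 13 (TMSOTf cat., −78 °C) gives the α-iodo enol silane 6-{[(6S)-6-ArB-3-iodo-4-(trimethylsilyloxy)-5,6-dihydro-2H-pyran-2-yl]methyl}-2,2-dimethyl-4H-1,3-dioxin-4-one F4. Mild aqueous work-up gives the α-iodo ketone 6-{[(6S)-6-ArB-3-iodo-4-oxotetrahydro-2H-pyran-2-yl]methyl}-2,2-dimethyl-4H-1,3-dioxin-4-one F5, and DBU (CH2Cl2, 0 °C) eliminates HI across the former enone carbons to return 15.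

**Further compounds**
F1 | step 7 | methyl 4-[(2S)-2-ArB-4-oxo-3,4-dihydro-2H-pyran-6-yl]-3-oxobutanoate | COC(=O)CC(=O)CC1=CC(=O)C[C@@H](c2cc(CC=C(C)C)c3OC(C)(C)C=Cc3c2OCOC)O1
F2 | step 4 | (1E,5S)-1-chloro-5-hydroxy-5-ArB-pent-1-en-3-one | Cl/C=C/C(=O)C[C@H](O)c1cc(CC=C(C)C)c2OC(C)(C)C=Cc2c1OCOC
F3 | step 6 | (2S)-2-ArB-5-iodo-2,3-dihydro-4H-pyran-4-one | CC(C)=CCc1cc([C@@H]2CC(=O)C(I)=CO2)c(OCOC)c2c1OC(C)(C)C=C2
F4 | step 6 | 6-{[(6S)-6-ArB-3-iodo-4-(trimethylsilyloxy)-5,6-dihydro-2H-pyran-2-yl]methyl}-2,2-dimethyl-4H-1,3-dioxin-4-one | C[Si](C)(C)OC1=C(I)C(CC2=CC(=O)OC(C)(C)O2)O[C@H](c2cc(CC=C(C)C)c3OC(C)(C)C=Cc3c2OCOC)C1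
F5 | step 6 | 6-{[(6S)-6-ArB-3-iodo-4-oxotetrahydro-2H-pyran-2-yl]methyl}-2,2-dimethyl-4H-1,3-dioxin-4-one | O=C1C(I)C(CC2=CC(=O)OC(C)(C)O2)O[C@H](c2cc(CC=C(C)C)c3OC(C)(C)C=Cc3c2OCOC)C1
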